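Everything rests on cutting the C6–O and C9–O bonds together. In ring B the C6 ester oxygen and the C9 tertiary hydroxyl lie 1,4 to each other across the C7=C8 alkene, which is the imprint of dioxygen added to a 6,8-diene. One photooxygenation of a sclareolide-derived diene (C8 methyl, C9 silyloxymethyl, C5 and C10 already fixed) therefore makes both C–O bonds from the α-face as a 6α,9α-endoperoxide, sets C9 and leaves C7=C8. Base-induced peroxide opening, oxidation of C11 to a protected acid, ketone reduction to the 6β-alcohol, C12 oxidation, acylation with octatrienoic acid and ester cleavage finish the target.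

Key step: step 10

Remark: drimane numbering is used (C5/C10 ring fusion, C11 on C9, C12 on C8).
Assumption: the target is treated as the open hydroxy acid–aldehyde that is drawn; a lactol tautomer between C11 and C12, if it forms, is the same compound in equilibrium.

Step 1
Reactants: 1 (+)-sclareolide
Product: 2 11-hydroxysclareolide (hydroxyl on the lactone α-carbon C11, either epimer)
Conditions: KN(SiMe3)2, THF, −78 °C; then trans-2-(phenylsulfonyl)-3-phenyloxaziridine, −78 °C; AcOH quench
Reagents that add atoms: trans-2-(phenylsulfonyl)-3-phenyloxaziridine, O=S(=O)(c1ccccc1)N1OC1c1ccccc1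
Why: Davis oxidation: the potassium enolate of the γ-lactone, which can form only at C11, is hydroxylated by the N-sulfonyloxaziridine, presumably from the face remote from the C10 methyl, and the configuration of this new centre is irrelevant because C11 becomes an aldehyde carbon in step 3.

Step 2
Reactants: 2 11-hydroxysclareolide
Product: 3 homodrimane-8α,11,12-triol (8α-OH, 8β-CH3, 9β-(1,2-dihydroxyethyl), C11 epimers)
Conditions: LiAlH4, THF, 0 °C → rt; aqueous work-up
Reagents that add atoms: none
Why: LiAlH4 reduction of a lactone to the diol opens the ring to the primary C12 alcohol and the free tertiary 8α-hydroxyl without touching any ring stereocentre.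

Step 3
Reactants: 3 homodrimane-8α,11,12-triol
Product: 4 8α-hydroxydriman-11-al (9β-CHO, 9α-H)
Conditions: NaIO4, THF–H2O, 0 °C → rt
Reagents that add atoms: none
Why: Malaprade glycol cleavage cuts only the vicinal C11–C12 diol, expelling C12 as formaldehyde and leaving the 9β-formyl group, while the 1,3-related tertiary hydroxyl is inert and the neutral, cold medium spares the aldol from retro-aldol cleavage or C9 epimerisation.

Step 4
Reactants: 4 8α-hydroxydriman-11-al
Product: 6 drim-8-en-11-al, via 8α-mesylate 5 (not isolated)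
Conditions: MsCl, Et3N, CH2Cl2, 0 °C; then DBU, 0 °C → rt
Reagents that add atoms: none
Why: Aldol-type dehydration by mesylation and E1cB elimination: the tertiary 8α-mesylate is expelled through the enolate of the C11 aldehyde, so the double bond forms between C8 and C9 in conjugation, and DBU draws any deconjugated isomer into the tetrasubstituted enal, which avoids the alkene mixtures of a plain tertiary-alcohol dehydration.

Step 5
Reactants: 6 drim-8-en-11-al
Product: 7 drim-8-en-11-ol
Conditions: NaBH4, CeCl3·7H2O, MeOH, 0 °C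
Reagents that add atoms: none
Why: Luche 1,2-reduction: borohydride with CeCl3 attacks only the carbonyl of the hindered enal, whose β-carbon is fully substituted, to give the primary allylic alcohol.

Step 6
Reactants: 7 drim-8-en-11-ol
Product: 8 11-(tert-butyldimethylsilyloxy)drim-8-ene
Conditions: TBSCl, imidazole, DMF, rt
Reagents that add atoms: tert-butyldimethylsilyl chloride, CC(C)(C)[Si](C)(C)Cl
Why: Imidazole-promoted silylation of the primary alcohol gives a silyl ether that tolerates the oxidant, the lithium amide and the singlet oxygen used next and keeps the later diene electron-rich.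

Step 7
Reactants: 8 11-(tert-butyldimethylsilyloxy)drim-8-ene
Product: 9 11-(tert-butyldimethylsilyloxy)drim-8-en-7-one
Conditions: CrO3, 3,5-dimethylpyrazole, CH2Cl2, −20 °C
Reagents that add atoms: chromium trioxide, O=[Cr](=O)=O
Why: Allylic oxidation with the CrO3–3,5-dimethylpyrazole complex turns the ring methylene C7, rather than the C12 methyl or the oxygen-bearing C11, into the enone carbonyl, a conversion known for 11-oxygenated drim-8-enes.

Step 8
Reactants: 9 11-(tert-butyldimethylsilyloxy)drim-8-en-7-one
Product: 10 (E)-tosylhydrazone of 9 (NHTs syn to C6)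
Conditions: TsNHNH2, EtOH, 70 °C
Reagents that add atoms: p-toluenesulfonohydrazide, Cc1ccc(cc1)S(=O)(=O)NN
Why: Hydrazone condensation at the only carbonyl group, with the sulfonamide nitrogen expected anti to the fully substituted C8 and therefore syn to the C6 methylene, as the next step requires.

Step 9
Reactants: 10 (E)-tosylhydrazone of 9
Product: 11 11-(tert-butyldimethylsilyloxy)drima-6,8-diene
Conditions: LiN(iPr)2 (3 equiv), THF, −78 °C → rt; H2O
Reagents that add atoms: none
Why: Shapiro reaction of an α,β-unsaturated tosylhydrazone: after N–H removal a second equivalent of base abstracts a C6 hydrogen syn to nitrogen, sulfinate and N2 leave, and protonation of the C7 vinyl anion gives the homoannular 6,8-diene regiospecifically because C8 carries no hydrogen.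

Step 10
Reactants: 11 11-(tert-butyldimethylsilyloxy)drima-6,8-diene
Product: 12 6α,9α-epidioxy-11-(tert-butyldimethylsilyloxy)drim-7-ene
Conditions: O2, 5,10,15,20-tetraphenylporphyrin (cat.), visible light, CH2Cl2, −30 °C
Reagents that add atoms: dioxygen, O=O
Why: Visible-light sensitisation turns ground-state O2 into singlet oxygen, which adds as the 2π partner to the s-cis 6,8-diene held in ring B in a concerted suprafacial [4+2] cycloaddition, forming C6–O and C9–O together and moving the remaining alkene to C7=C8. The closest known reaction type is the photooxygenation of homoannular cyclohexadienes to endoperoxides, as with steroidal 5,7-dienes and α-terpinene. The one new ring, a six-membered 1,2-dioxene within a 2,3-dioxabicyclo[2.2.2]octene, is closed by cycloaddition, both of its new bonds arising in the same step. C6 and C9 are both set by substrate control: the axial C10 methyl and the 4β-methyl shield the β-face of ring B, so oxygen arrives from the α-face, and the peroxide bridge forces the two new C–O bonds to be cis. The step needs cycloaddition to beat the ene pathways and α-attack to beat β-attack; the locked cisoid diene, the low temperature and a non-polar medium favour the former, and the C5 and C10 centres bought with sclareolide secure the latter.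

Step 11
Reactants: 12 6α,9α-epidioxy-11-(tert-butyldimethylsilyloxy)drim-7-ene
Product: 14 9α,11-dihydroxydrim-7-en-6-one, via 11-O-silyl hydroxy enone 13 (not isolated)
Conditions: Et3N, CH2Cl2, 0 °C → rt; then HF·pyridine, THF, 0 °C → rt
Reagents that add atoms: none
Why: Kornblum–DeLaMare rearrangement followed by fluoride desilylation: the amine removes H6, the only hydrogen on a peroxide-bearing carbon, so the O–O bond breaks to the C6 ketone and the 9α-alcohol with C9 untouched, and HF·pyridine then frees the primary C11 hydroxyl without harming the γ-hydroxy enone.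

Step 12
Reactants: 14 9α,11-dihydroxydrim-7-en-6-one
Product: 16 9α-hydroxy-6-oxodrim-7-en-11-oic acid, via 11-aldehyde 15 (not isolated)
Conditions: TEMPO (cat.), NaOCl (cat.), NaClO2, MeCN–NaH2PO4/Na2HPO4 buffer (pH 6.7), 20 °C
Reagents that add atoms: sodium chlorite, [Na+].[O-]Cl=O
Why: Anelli–Zhao oxidation: the oxoammonium form of TEMPO oxidises only the primary alcohol of the primary/tertiary 1,2-diol to the α-hydroxy aldehyde, which chlorite converts at once (Pinnick-type) to the acid, the tertiary alcohol and the enone being inert and the temperature kept low because 16 is a vinylogous β-keto acid.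

Step 13
Reactants: 16 9α-hydroxy-6-oxodrim-7-en-11-oic acid
Product: 17 tert-butyl 9α-hydroxy-6-oxodrim-7-en-11-oate
Conditions: tert-butyl 2,2,2-trichloroacetimidate, CH2Cl2–cyclohexane, rt
Reagents that add atoms: tert-butyl 2,2,2-trichloroacetimidate, CC(C)(C)OC(=N)C(Cl)(Cl)Cl
Why: Imidate esterification: the carboxylic acid protonates the trichloroacetimidate and is alkylated on oxygen under near-neutral conditions while the hindered tertiary alcohol stays free, and the bulky ester later resists lactonisation by a C12 hydroxyl.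

Step 14
Reactants: 17 tert-butyl 9α-hydroxy-6-oxodrim-7-en-11-oate
Product: 18 tert-butyl 6β,9α-dihydroxydrim-7-en-11-oate
Conditions: NaBH4, CeCl3·7H2O, MeOH, −40 °C
Reagents that add atoms: none
Why: Luche reduction: 1,2-hydride delivery to the enone carbonyl occurs on the α-face because the axial C10 methyl and the 4β-methyl block the β-face, which sets C6 as the axial 6β-alcohol, while the tert-butyl ester is untouched.

Step 15
Reactants: 18 tert-butyl 6β,9α-dihydroxydrim-7-en-11-oate
Product: 20 tert-butyl 6β,9α-dihydroxy-12-oxodrim-7-en-11-oate, via 12-alcohol 19 (not isolated)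
Conditions: SeO2, 1,4-dioxane, 80 °C
Reagents that add atoms: selenium dioxide, O=[Se]=O
Why: Riley oxidation: the ene reaction of SeO2 places selenium on C7 and takes a hydrogen from the methyl on the more substituted alkene carbon C8, and the [2,3]-shift and further oxidation of the transient 12-alcohol give the enal, as known for C12 of drim-7-enes, while the tert-butyl ester keeps that alcohol from lactonising.

Step 16
Reactants: 20 tert-butyl 6β,9α-dihydroxy-12-oxodrim-7-en-11-oate; 21 (2E,4E,6E)-octa-2,4,6-trienoic acid
Product: 23 tert-butyl 9α-hydroxy-6β-[(2E,4E,6E)-octa-2,4,6-trienoyloxy]-12-oxodrim-7-en-11-oate, via mixed anhydride 22 (not isolated)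
Conditions: 21, 2,4,6-trichlorobenzoyl chloride, Et3N, toluene, rt; then 20, DMAP, toluene, rt → 40 °C
Reagents that add atoms: none
Why: Yamaguchi esterification: the mixed anhydride passes the trienoyl group through its acyl-DMAP salt to the secondary 6β-hydroxyl, the tertiary 9α-hydroxyl being unreactive, with retention at C6 and no change in the all-E triene.

Step 17
Reactants: 23 tert-butyl 9α-hydroxy-6β-[(2E,4E,6E)-octa-2,4,6-trienoyloxy]-12-oxodrim-7-en-11-oate
Product: 24 ustusoic acid B
Conditions: CF3CO2H, CH2Cl2, 0 °C
Reagents that add atoms: none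
Why: Acidolysis of the tert-butyl ester by loss of isobutene frees the C11 acid, while the trienoate, the enal and the tertiary alcohol, whose ionisation is disfavoured by the adjacent carbonyl groups, should survive brief cold acid.

Compound list
1 | (+)-sclareolide | C1C[C@@]3(C)OC(=O)C[C@@H]3[C@@]2(C)CCCC(C)(C)[C@H]12 | starting material
2 | 11-hydroxysclareolide (C11 epimers) | C1C[C@@]3(C)OC(=O)C(O)[C@@H]3[C@@]2(C)CCCC(C)(C)[C@H]12 | intermediate
3 | homodrimane-8α,11,12-triol (C11 epimers) | C1C[C@@](C)(O)[C@H](C(O)CO)[C@@]2(C)CCCC(C)(C)[C@H]12 | intermediate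
4 | 8α-hydroxydriman-11-al | C1C[C@@](C)(O)[C@H](C=O)[C@@]2(C)CCCC(C)(C)[C@H]12 | intermediate
5 | 8α-(methylsulfonyloxy)driman-11-al | C1C[C@@](C)(OS(C)(=O)=O)[C@H](C=O)[C@@]2(C)CCCC(C)(C)[C@H]12 | intermediate (not isolated)
6 | drim-8-en-11-al | C1CC(C)=C(C=O)[C@@]2(C)CCCC(C)(C)[C@H]12 | intermediate
7 | drim-8-en-11-ol | C1CC(C)=C(CO)[C@@]2(C)CCCC(C)(C)[C@H]12 | intermediate
8 | 11-(tert-butyldimethylsilyloxy)drim-8-ene | C1CC(C)=C(CO[Si](C)(C)C(C)(C)C)[C@@]2(C)CCCC(C)(C)[C@H]12 | intermediate
9 | 11-(tert-butyldimethylsilyloxy)drim-8-en-7-one | C1C(=O)C(C)=C(CO[Si](C)(C)C(C)(C)C)[C@@]2(C)CCCC(C)(C)[C@H]12 | intermediate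
10 | (E)-tosylhydrazone of 9 | C1/C(=N\NS(=O)(=O)c3ccc(C)cc3)C(C)=C(CO[Si](C)(C)C(C)(C)C)[C@@]2(C)CCCC(C)(C)[C@H]12 | intermediate
11 | 11-(tert-butyldimethylsilyloxy)drima-6,8-diene | C1=CC(C)=C(CO[Si](C)(C)C(C)(C)C)[C@@]2(C)CCCC(C)(C)[C@H]12 | intermediate
12 | 6α,9α-epidioxy-11-(tert-butyldimethylsilyloxy)drim-7-ene | O3[C@H]1C=C(C)[C@](O3)(CO[Si](C)(C)C(C)(C)C)[C@@]2(C)CCCC(C)(C)[C@H]12 | intermediate
13 | 9α-hydroxy-11-(tert-butyldimethylsilyloxy)drim-7-en-6-one | O=C1C=C(C)[C@](O)(CO[Si](C)(C)C(C)(C)C)[C@@]2(C)CCCC(C)(C)[C@H]12 | intermediate (not isolated)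
14 | 9α,11-dihydroxydrim-7-en-6-one | O=C1C=C(C)[C@](O)(CO)[C@@]2(C)CCCC(C)(C)[C@H]12 | intermediate
15 | 9α-hydroxy-6-oxodrim-7-en-11-al | O=C1C=C(C)[C@](O)(C=O)[C@@]2(C)CCCC(C)(C)[C@H]12 | intermediate (not isolated)
16 | 9α-hydroxy-6-oxodrim-7-en-11-oic acid | O=C1C=C(C)[C@](O)(C(=O)O)[C@@]2(C)CCCC(C)(C)[C@H]12 | intermediate
17 | tert-butyl 9α-hydroxy-6-oxodrim-7-en-11-oate | O=C1C=C(C)[C@](O)(C(=O)OC(C)(C)C)[C@@]2(C)CCCC(C)(C)[C@H]12 | intermediate
18 | tert-butyl 6β,9α-dihydroxydrim-7-en-11-oate | O[C@@H]1C=C(C)[C@](O)(C(=O)OC(C)(C)C)[C@@]2(C)CCCC(C)(C)[C@H]12 | intermediate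
19 | tert-butyl 6β,9α,12-trihydroxydrim-7-en-11-oate | O[C@@H]1C=C(CO)[C@](O)(C(=O)OC(C)(C)C)[C@@]2(C)CCCC(C)(C)[C@H]12 | intermediate (not isolated)
20 | tert-butyl 6β,9α-dihydroxy-12-oxodrim-7-en-11-oate | O[C@@H]1C=C(C=O)[C@](O)(C(=O)OC(C)(C)C)[C@@]2(C)CCCC(C)(C)[C@H]12 | intermediate
21 | (2E,4E,6E)-octa-2,4,6-trienoic acid | C/C=C/C=C/C=C/C(=O)O | starting material
22 | (2E,4E,6E)-octa-2,4,6-trienoic 2,4,6-trichlorobenzoic anhydride | C/C=C/C=C/C=C/C(=O)OC(=O)c1c(Cl)cc(Cl)cc1Cl | intermediate (not isolated)
23 | tert-butyl 9α-hydroxy-6β-[(2E,4E,6E)-octa-2,4,6-trienoyloxy]-12-oxodrim-7-en-11-oate | C/C=C/C=C/C=C/C(=O)O[C@@H]1C=C(C=O)[C@](O)(C(=O)OC(C)(C)C)[C@@]2(C)CCCC(C)(C)[C@H]12 | intermediate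
24 | ustusoic acid B, 9α-hydroxy-6β-[(2E,4E,6E)-octa-2,4,6-trienoyloxy]-12-oxodrim-7-en-11-oic acid | C/C=C/C=C/C=C/C(=O)O[C@@H]1C=C(C=O)[C@](O)(C(=O)O)[C@@]2(C)CCCC(C)(C)[C@H]12 | target

Total step count: 17.
Longest linear sequence: 17 steps, from 1 to 24; acid 21 enters at step 16 without steps of its own.

Steps most likely to fail

Step 10. Singlet oxygen may be diverted into ene (hydroperoxide) channels at the tetrasubstituted C8=C9 bond, or facial discrimination may be incomplete. The fallback installs the two oxygens stepwise through a vinyl epoxide and sets out from 11. Buffered mCPBA (NaHCO3, CH2Cl2, −20 °C) should epoxidise the more electron-rich C8=C9 bond from the α-face to give 8α,9α-epoxy-11-(tert-butyldimethylsilyloxy)drim-6-ene F1. Acid-catalysed conjugate hydrolysis (cat. HClO4, THF–H2O, 0 °C) should open the allylic C8–O bond with water entering at C6, giving 11-(tert-butyldimethylsilyloxy)drim-7-ene-6ξ,9α-diol F2, whose C6 configuration does not matter. Oxidation of the secondary allylic alcohol with MnO2 in CH2Cl2 comes back to the route at 13, which is desilylated as in step 11.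

Step 15. The free 6β-allylic alcohol may be over-oxidised, the oxidation may stall at alcohol 19, or the ene step may be sluggish at the hindered, inductively deactivated C7=C8 bond. The fallback oxidises C12 one stage earlier and sets out from 17. SeO2 in dioxane at 90 °C acts on the enone, where the γ-methyl is activated through the dienol and no secondary alcohol is present, to give tert-butyl 9α-hydroxy-6,12-dioxodrim-7-en-11-oate F3. Luche reduction (NaBH4, CeCl3·7H2O, MeOH, −40 °C) of both carbonyls gives 19, isolated cold. TEMPO (cat.) with PhI(OAc)2 in CH2Cl2, selective for the primary allylic alcohol, comes back to the route at 20.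

Step 7. The oxidant may attack the oxygen-bearing allylic C11 or the C12 methyl instead of C7, or the silyl ether may be lost. The fallback replaces the ketone–hydrazone sequence by allylic bromination and dehydrobromination and sets out from 8. NBS with a radical initiator (AIBN, PhCF3, 80 °C) should give 7ξ-bromo-11-(tert-butyldimethylsilyloxy)drim-8-ene F4. DBU in toluene at 80 °C then eliminates toward C6 and comes back to the route at 11, bypassing 9 and 10.

Further compounds
F1 | step 10 | 8α,9α-epoxy-11-(tert-butyldimethylsilyloxy)drim-6-ene | C1=C[C@@]3(C)O[C@@]3(CO[Si](C)(C)C(C)(C)C)[C@@]2(C)CCCC(C)(C)[C@H]12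
F2 | step 10 | 11-(tert-butyldimethylsilyloxy)drim-7-ene-6ξ,9α-diol | OC1C=C(C)[C@](O)(CO[Si](C)(C)C(C)(C)C)[C@@]2(C)CCCC(C)(C)[C@H]12
F3 | step 15 | tert-butyl 9α-hydroxy-6,12-dioxodrim-7-en-11-oate | O=C1C=C(C=O)[C@](O)(C(=O)OC(C)(C)C)[C@@]2(C)CCCC(C)(C)[C@H]12
F4 | step 7 | 7ξ-bromo-11-(tert-butyldimethylsilyloxy)drim-8-ene | C1C(Br)C(C)=C(CO[Si](C)(C)C(C)(C)C)[C@@]2(C)CCCC(C)(C)[C@H]12
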